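Answer 3 questions on two flasks.

common to all: starting material 0.092 M

| run | coupling partner | remark | time |
|---|---|---|---|
| south-east | 0.13 M | run made earlier |  |
| south-west | 0.18 M | run made earlier |  |
| north | 0.29 M | run made earlier |  |
| grey | 0.110 M |  | 4.0 d |
| green | 0.276 M |  | 4.0 d |

| run | time / d | first product / % | starting material / % |
|---|---|---|---|
| south-east | 0.333 | 42 | 50 |
| south-east | 0.625 | 51 | 30 |
| south-east | 1.04 | 53 | 23 |
| south-east | 2.00 | 51 | 13 |
| south-east | 4.00 | 41 | 3 |
| south-west | 0.333 | 50 | 35 |
| south-west | 0.625 | 53 | 18 |
| south-west | 1.04 | 52 | 10 |
| south-west | 2.00 | 50 | 4 |
| south-west | 4.00 | 35 | 2 |
| north | 0.833 | 46 | 5 |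
| north | 1.67 | 35 | 0 |
| north | 2.50 | 31 | 1 |
| north | 3.00 | 27 | 0 |
| north | 4.00 | 28 | 1 |

(each reading ± 1.5 percentage points)



- which of these holds the largest part of the starting material at the end of grey (starting material / double product / first product)
- which of these holds the largest part of the starting material at the end of green (starting material / double product / first product)
- final first product in green, as a percentage of the starting material charged

Solve each end, then join them. At the early end, north already reads 0% starting material at 1.67 d. At the late end, its first product still moves from 35% there to 28% at 4.00 d. These two readings, each with a scatter of 1.5 percentage points, give 7.24 d as the tail half-life: the time first product takes to halve over that stretch.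

Green has c(coupling partner) of 0.276 M against 0.29 M in north, on the same charge of starting material. So take north's 28% as my figure for green, with 71.0% of the charge past first product, and commit to double product there. At 4.00 d first product reads 41% in south-east, 35% in south-west and 28% in north, in order of increasing c(coupling partner), and grey has less c(coupling partner) than south-east. So commit to first product in grey, as a judgement: these readings do not say how the other 56.0% of the charge in south-east divides.

The forecast gives first product for grey, double product for green and 29% against my 28%, because green “nearly repeats north”.

The flasks give first product in grey, double product in green and 27.2% for first product in green.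

    starting material + coupling partner → first product (k = 0.890 L mol⁻¹ h⁻¹)
    coupling partner + first product ⇌ double product (K = 8.60 L mol⁻¹, k = 0.370 L mol⁻¹ h⁻¹)
    2 starting material → homo dimer (k = 0.00290 L mol⁻¹ h⁻¹)
    first product → over-reaction product (k = 0.00990 h⁻¹)

In green, first product and double product exchange with a relaxation half-life of 0.269 d, short against the 4.0 d of the run, while the slowest mode of the whole flask at that time has a half-life of 6.29 d, beside the tail half-life of 7.24 d. Run the tail half-life on green: from 34.6% at 2.00 d it gives 28.6% at 4.0 d, where the flask holds 27.2%; from that value it gives 15.3% at 10 d, and green left that long holds 14.5%.

(All runs stem from a simulated flask from invented constants.)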